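The pyran of the dimethoxychromene (ring B) is cut at its C4–C4a bond. The precursor is an aryl 1,1-dimethylpropargyl ether in which the ether oxygen (future O1) sits para to the carbon bearing the stereocentre, flanked by two equivalent ortho CH carbons (future C4a and C8) and two meta OMe groups. This local twofold symmetry of the ring B benzene removes the regiochemical question. On heating, the oxygen tether delivers the alkyne terminus to the ortho carbon and the pyran closes in one protecting-group-free operation. The stereocentre is set earlier by an enantioselective, biomimetic union of the ring A chromene with a para-vinylphenol whose OH later carries the propargyl unit.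

Key step: step 5

Assumption: the sense of induction of the chiral phosphoric acid in step 3 (TRIP, 3,3'-bis(2,4,6-triisopropylphenyl)-1,1'-binaphthyl-2,2'-diyl hydrogen phosphate) cannot be predicted with confidence; the antipode that delivers the (S) centre is to be fixed in a first screen.

Step 1
Reactants: 1 1-(2,4-dihydroxy-6-methoxyphenyl)ethan-1-one; 2 3-methylbut-2-enal
Product: 4 1-(5-hydroxy-7-methoxy-2,2-dimethyl-2H-chromen-6-yl)ethan-1-one, via o-quinone methide 3 (not isolated)
Conditions: 2 (1.5 equiv), EDDA (ethylenediammonium diacetate, 20 mol %), toluene, 110 °C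
Reagents that add atoms: none
Why: Formal [3+3] chromene annulation (Knoevenagel-type condensation, then oxa-6π electrocyclisation): the iminium ion of 2 should be attacked by the ring carbon between the two hydroxyls of 1, elimination gives o-quinone methide 3, and closure through the non-chelated oxygen leaves the acetyl group hydrogen-bonded to the remaining OH.

Step 2
Reactants: 5 4-hydroxy-2,6-dimethoxybenzaldehyde
Product: 6 4-ethenyl-3,5-dimethoxyphenol
Conditions: Ph3PCH3Br (2.5 equiv), KOtBu (3.5 equiv), THF, 0 °C to 50 °C; aqueous NH4Cl; 6 kept as a cold BHT-stabilised solution and used at once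
Reagents that add atoms: methyltriphenylphosphonium bromide, C[P+](c1ccccc1)(c1ccccc1)c1ccccc1.[Br-]
Why: Wittig methylenation, in which the excess base first forms the phenoxide and the unstabilised ylide should still take the deactivated aldehyde on gentle warming.

Step 3
Reactants: 4 1-(5-hydroxy-7-methoxy-2,2-dimethyl-2H-chromen-6-yl)ethan-1-one; 6 4-ethenyl-3,5-dimethoxyphenol
Product: 8 1-[5-hydroxy-3-[(1S)-1-(4-hydroxy-2,6-dimethoxyphenyl)ethyl]-7-methoxy-2,2-dimethyl-2H-chromen-6-yl]ethan-1-one, via para-quinone methide 7 (not isolated)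
Conditions: the enantiomer of TRIP (10 mol %) that gives the (S) centre, 4 (2 equiv, excess to be recovered), 6 added slowly, toluene, −20 °C; enantiomeric purity to be checked and raised by recrystallisation if needed
Reagents that add atoms: none
Why: Proposed new method: the acid protonates the vinyl CH2 of 6 to give para-quinone methide 7 held to the chiral phosphate through its phenolic OH, the nucleophilic C3 of the styrene-type alkene of 4 adds to the exocyclic carbon on the face left open by the 3,3'-aryl groups of the catalyst (this sets the (S) centre), and the resulting C4 benzylic cation, stabilised by the ortho and para oxygens of ring A, loses H3 to the phosphate to restore the chromene; the closest known reaction types are chiral-phosphoric-acid-catalysed 1,6-additions to para-quinone methides generated in situ, acid-catalysed alkenylations in which ortho-hydroxystyrenes act as vinyl nucleophiles, and the racemic acid-mediated hetero-dimerisation of 2,2-dimethylchromenes.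

Step 4
Reactants: 8 1-[5-hydroxy-3-[(1S)-1-(4-hydroxy-2,6-dimethoxyphenyl)ethyl]-7-methoxy-2,2-dimethyl-2H-chromen-6-yl]ethan-1-one; 9 3-chloro-3-methylbut-1-yne
Product: 10 1-[3-[(1S)-1-[2,6-dimethoxy-4-(2-methylbut-3-yn-2-yloxy)phenyl]ethyl]-5-hydroxy-7-methoxy-2,2-dimethyl-2H-chromen-6-yl]ethan-1-one
Conditions: 9 (1.3 equiv), DBU (1.5 equiv), CuCl2·2H2O (1 mol %), MeCN, 0 °C
Reagents that add atoms: none
Why: Copper-catalysed O-alkylation of a phenol with a tertiary propargylic chloride, in which the unhindered ring B hydroxyl should react while the 5-OH of ring A is flanked by two substituents and locked in a hydrogen bond to the acetyl group.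

Step 5
Reactants: 10 1-[3-[(1S)-1-[2,6-dimethoxy-4-(2-methylbut-3-yn-2-yloxy)phenyl]ethyl]-5-hydroxy-7-methoxy-2,2-dimethyl-2H-chromen-6-yl]ethan-1-one
Product: 14 1-[3-[(1S)-1-(5,7-dimethoxy-2,2-dimethyl-2H-chromen-6-yl)ethyl]-5-hydroxy-7-methoxy-2,2-dimethyl-2H-chromen-6-yl]ethan-1-one (CNP0303487.1), via allenyl dienone 11 (not isolated), via allenyl phenol 12 (not isolated), via o-quinone methide 13 (not isolated)
Conditions: xylenes (0.02 M), 140 °C, argon
Reagents that add atoms: none
Why: This is the aromatic propargyl Claisen cascade, the standard thermal route from aryl 1,1-dimethylpropargyl ethers to 2,2-dimethyl-2H-chromenes: a [3,3] sigmatropic shift breaks the O–CMe2 bond and joins the alkyne terminus (future C4) to the ortho ring carbon (future C4a) to give allenyl dienone 11, enolisation gives allenyl phenol 12, a 1,5-hydrogen shift from OH to the central allene carbon gives o-quinone methide 13, and a thermal oxa-6π electrocyclisation re-forms the O–CMe2 bond. The pyran of ring B is thus closed by the new C4–C4a bond in a net 6-endo hydroarylation of the alkyne, with the ether oxygen as the tether that forces ortho delivery and a disrotatory 6π closure as the last event. No stereocentre is formed, and the existing (S) benzylic centre lies para to the reacting oxygen, outside both pericyclic arrays, so it should pass through unchanged. The only selectivity needed is ortho regioselectivity, and the substrate secures it because the two ortho carbons of ring B are interchanged by rotation about the aryl–CH bond, so both lead to 14. Ring A should stay inert because its pyran is already closed and its 5-OH is tied up in the hydrogen bond to the acetyl group.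

Compound list
1 | 1-(2,4-dihydroxy-6-methoxyphenyl)ethan-1-one | CC(=O)c1c(O)cc(O)cc1OC | starting material
2 | 3-methylbut-2-enal | CC(C)=CC=O | starting material
3 | o-quinone methide, 4-acetyl-3-hydroxy-5-methoxy-2-(3-methylbut-2-en-1-ylidene)cyclohexa-3,5-dien-1-one (alkene geometry not defined) | CC(=O)C1=C(O)C(=CC=C(C)C)C(=O)C=C1OC | intermediate
4 | 1-(5-hydroxy-7-methoxy-2,2-dimethyl-2H-chromen-6-yl)ethan-1-one (ring A chromene) | COc1cc2c(c(O)c1C(C)=O)C=CC(C)(C)O2 | intermediate
5 | 4-hydroxy-2,6-dimethoxybenzaldehyde | O=Cc1c(OC)cc(O)cc1OC | starting material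
6 | 4-ethenyl-3,5-dimethoxyphenol | C=Cc1c(OC)cc(O)cc1OC | intermediate
7 | para-quinone methide, 4-ethylidene-3,5-dimethoxycyclohexa-2,5-dien-1-one | CC=C1C(OC)=CC(=O)C=C1OC | intermediate
8 | 1-[5-hydroxy-3-[(1S)-1-(4-hydroxy-2,6-dimethoxyphenyl)ethyl]-7-methoxy-2,2-dimethyl-2H-chromen-6-yl]ethan-1-one | COc1cc2c(c(O)c1C(C)=O)C=C([C@H](C)c1c(OC)cc(O)cc1OC)C(C)(C)O2 | intermediate
9 | 3-chloro-3-methylbut-1-yne | CC(C)(Cl)C#C | starting material
10 | 1-[3-[(1S)-1-[2,6-dimethoxy-4-(2-methylbut-3-yn-2-yloxy)phenyl]ethyl]-5-hydroxy-7-methoxy-2,2-dimethyl-2H-chromen-6-yl]ethan-1-one | COc1cc2c(c(O)c1C(C)=O)C=C([C@H](C)c1c(OC)cc(OC(C)(C)C#C)cc1OC)C(C)(C)O2 | intermediate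
11 | allenyl dienone, 1-[3-[(1S)-1-[2,6-dimethoxy-3-(3-methylbuta-1,2-dien-1-yl)-4-oxocyclohexa-1,5-dien-1-yl]ethyl]-5-hydroxy-7-methoxy-2,2-dimethyl-2H-chromen-6-yl]ethan-1-one (configuration at the sp3 ring carbon not defined) | COc1cc2c(c(O)c1C(C)=O)C=C([C@H](C)C1=C(OC)C(C=C=C(C)C)C(=O)C=C1OC)C(C)(C)O2 | intermediate
12 | allenyl phenol, 1-[5-hydroxy-3-[(1S)-1-[4-hydroxy-2,6-dimethoxy-3-(3-methylbuta-1,2-dien-1-yl)phenyl]ethyl]-7-methoxy-2,2-dimethyl-2H-chromen-6-yl]ethan-1-one | COc1cc2c(c(O)c1C(C)=O)C=C([C@H](C)c1c(OC)cc(O)c(C=C=C(C)C)c1OC)C(C)(C)O2 | intermediate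
13 | o-quinone methide, 1-[3-[(1S)-1-[2,6-dimethoxy-3-(3-methylbut-2-en-1-ylidene)-4-oxocyclohexa-1,5-dien-1-yl]ethyl]-5-hydroxy-7-methoxy-2,2-dimethyl-2H-chromen-6-yl]ethan-1-one (alkene geometry not defined) | COc1cc2c(c(O)c1C(C)=O)C=C([C@H](C)C1=C(OC)C(=CC=C(C)C)C(=O)C=C1OC)C(C)(C)O2 | intermediate
14 | 1-[3-[(1S)-1-(5,7-dimethoxy-2,2-dimethyl-2H-chromen-6-yl)ethyl]-5-hydroxy-7-methoxy-2,2-dimethyl-2H-chromen-6-yl]ethan-1-one (CNP0303487.1) | COc1cc2c(c(O)c1C(C)=O)C=C([C@H](C)c1c(OC)cc3c(c1OC)C=CC(C)(C)O3)C(C)(C)O2 | target

Total step count: 5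
Longest linear sequence: 4 steps (step 1 or step 2, then steps 3, 4 and 5)

Steps most likely to fail

Step 3 (Proposed new method). What may go wrong: weak facial discrimination in the phosphate/para-quinone methide ion pair, cationic self-oligomerisation of the vinylphenol, and alkylation at the aromatic C8 of the ring A chromene instead of at C3. Fallback with known chemistry, setting out from 4 and 6 and returning at 8: the two partners are coupled without asymmetric induction with diphenyl phosphate (10 mol %) in toluene at 0 °C, the acid-mediated hetero-dimerisation known for electron-rich styrenes and 2,2-dimethylchromenes. This should give racemic 1-[5-hydroxy-3-[1-(4-hydroxy-2,6-dimethoxyphenyl)ethyl]-7-methoxy-2,2-dimethyl-2H-chromen-6-yl]ethan-1-one F1. Preparative supercritical-fluid chromatography on an amylose tris(3,5-dimethylphenylcarbamate) phase then separates it into 8, which re-enters the route at step 4, and 1-[5-hydroxy-3-[(1R)-1-(4-hydroxy-2,6-dimethoxyphenyl)ethyl]-7-methoxy-2,2-dimethyl-2H-chromen-6-yl]ethan-1-one F2, which is set aside.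

Step 1. What may go wrong: regiochemical leakage, with attack through the ring carbon between OH and OMe leading to the 7-hydroxy-5-methoxy isomer, and slow iminium formation. Fallback, setting out from 1 and returning at 4: the non-chelated 4-OH of 1 is alkylated with 9 (DBU, CuCl2·2H2O cat., MeCN, 0 °C) to give 1-[2-hydroxy-6-methoxy-4-(2-methylbut-3-yn-2-yloxy)phenyl]ethan-1-one F3. Heating F3 in xylenes at 140 °C should bring about the propargyl Claisen rearrangement and electrocyclisation. The bond fixation of the chelated acetophenone directs the migration to the carbon between the two oxygens, which gives 4.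

Step 2. What may go wrong: sluggish carbonyl addition to the phenoxide-deactivated aldehyde, and acid- or heat-induced oligomerisation of the electron-rich vinylphenol during isolation. Fallback, setting out from 5 and returning at 6: silylation (TBSCl, imidazole, DMF) gives 4-[tert-butyl(dimethyl)silyl]oxy-2,6-dimethoxybenzaldehyde F4. Wittig methylenation (Ph3PCH3Br, KOtBu, THF, 0 °C) of this now ordinary aryl aldehyde gives tert-butyl-(4-ethenyl-3,5-dimethoxyphenoxy)dimethylsilane F5. Buffered desilylation (TBAF, AcOH, THF, 0 °C) then releases 6 as a cold solution that is taken directly into step 3.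

Further compounds
F1 | step 3 | racemic 1-[5-hydroxy-3-[1-(4-hydroxy-2,6-dimethoxyphenyl)ethyl]-7-methoxy-2,2-dimethyl-2H-chromen-6-yl]ethan-1-one | COc1cc2c(c(O)c1C(C)=O)C=C(C(C)c1c(OC)cc(O)cc1OC)C(C)(C)O2
F2 | step 3 | 1-[5-hydroxy-3-[(1R)-1-(4-hydroxy-2,6-dimethoxyphenyl)ethyl]-7-methoxy-2,2-dimethyl-2H-chromen-6-yl]ethan-1-one | COc1cc2c(c(O)c1C(C)=O)C=C([C@@H](C)c1c(OC)cc(O)cc1OC)C(C)(C)O2
F3 | step 1 | 1-[2-hydroxy-6-methoxy-4-(2-methylbut-3-yn-2-yloxy)phenyl]ethan-1-one | CC(=O)c1c(O)cc(OC(C)(C)C#C)cc1OC
F4 | step 2 | 4-[tert-butyl(dimethyl)silyl]oxy-2,6-dimethoxybenzaldehyde | O=Cc1c(OC)cc(O[Si](C)(C)C(C)(C)C)cc1OC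
F5 | step 2 | tert-butyl-(4-ethenyl-3,5-dimethoxyphenoxy)dimethylsilane | C=Cc1c(OC)cc(O[Si](C)(C)C(C)(C)C)cc1OC
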